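There were 4 questions, and the one asking for a number was how much complex with two exchanged stands in larch at the end.

| flask | starting complex | incoming ligand | leaving ligand | capture agent | remark | time |
|---|---|---|---|---|---|---|
| Sunday's | 13 mM | 11 mM | 6.5 mM | 3.9 mM | run made earlier |  |
| Friday's | 13 mM | 25 mM | 6.5 mM | 3.9 mM | run made earlier |  |
| Thursday's | 13 mM | 62 mM | 6.5 mM | 3.9 mM | run made earlier |  |
| cedar | 13 mM | 13.0 mM | 6.50 mM | 3.90 mM |  | 12 min |
| oak | 13 mM | 52.0 mM | 6.50 mM | 3.90 mM |  | 12 min |
| larch | 13 mM | 32.5 mM | 6.50 mM | 3.90 mM |  | 12 min |

| run | time / min | complex with two exchanged / % | starting complex / % |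
|---|---|---|---|
| Sunday's | 0.667 | 1.9 | 89.7 |
| Sunday's | 1.50 | 0 | 84.4 |
| Sunday's | 4.00 | 0.2 | 72.3 |
| Sunday's | 8.00 | 2.1 | 60.3 |
| Friday's | 2.00 | 1.7 | 69.7 |
| Friday's | 4.00 | 4.0 | 55.6 |
| Friday's | 6.00 | 5.9 | 47.1 |
| Friday's | 8.00 | 7.2 | 40.0 |
| Thursday's | 2.00 | 6.9 | 48.1 |
| Thursday's | 4.00 | 15.1 | 33.0 |
| Thursday's | 6.00 | 23.4 | 23.9 |
| Thursday's | 8.00 | 24.8 | 19.4 |

(readings scatter by 1 percentage point)

- which of these holds the largest part of the starting complex at the end of cedar (complex with two exchanged / complex with one exchanged / starting complex)
- which of these holds the largest part of the starting complex at the end of oak (complex with two exchanged / complex with one exchanged / starting complex)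
- which of these holds the largest part of the starting complex at the end of larch (complex with two exchanged / complex with one exchanged / starting complex)
- complex with two exchanged at the end of larch, in percent of the starting complex charged

- the earlier runs were read with a standard deviation of 1 percentage point

I started with a loose bracket, which was an estimate. Friday's last reading, 7.2%, marked the low side, for larch had more ligand and more time. Thursday's last reading, 24.8%, marked the high side, with twice larch's ligand, but larch ran longer, so this mark was no strict bound.

To tighten this, I followed one molecule. Once it has left the starting complex, it reaches a fork: stop at one exchange or go on to the second. I defined the fork share g as the fraction of reacted starting complex standing as complex with two exchanged, divided by the incoming ligand charged. At 8.00 min, Friday's readings gave 0.00480 mM⁻¹ and Thursday's 0.00496 mM⁻¹, nearly equal, so I took 0.00488 mM⁻¹ as a reading for that time. This selectivity per mM gave an estimated share for larch of 15.9% at that same time.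

For the low end of my estimate I held that share and used Friday's reacted part, which gave 9.52%. For the high end I let the share grow again by the factor read from Thursday's run between 4.00 min and 8.00 min, 1.37, and used Thursday's reacted part, which gave 17.5%.

The forecast named starting complex for cedar, complex with one exchanged for oak and complex with one exchanged for larch, and put larch at 15% (11% to 20%), inside my bracket, noting: “The second exchange shows a lag and depends strongly on ligand”.

The flask gave starting complex in cedar at 48.5%, complex with one exchanged in oak at 38.8%, and complex with one exchanged in larch at 47.2%. Larch held 14.3% of complex with two exchanged, inside the bracket.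

    complex with two exchanged → over-reaction product (k = 0.120 min⁻¹)
    complex with one exchanged + incoming ligand ⇌ leaving ligand + complex with two exchanged (K = 1.20, k = 2.30 L mol⁻¹ min⁻¹)
    leaving ligand → by-product carried off (k = 0.780 min⁻¹)
    complex with one exchanged + capture agent → trapped intermediate (k = 0.470 L mol⁻¹ min⁻¹)
    starting complex + incoming ligand ⇌ leaving ligand + complex with one exchanged (K = 0.0700, k = 60.0 L mol⁻¹ min⁻¹)

Carried to larch's reacted part, g gives 11.8%, against 14.3% in the flask. Carried to oak, it gives 21.7%, against 23.8% in the flask. Larch's share of the reacted part stays at 19.1% mainly because the second exchange has the lower rate constant, 2.3 L mol⁻¹ min⁻¹ against 60 L mol⁻¹ min⁻¹. With that difference taken away, larch's complex with two exchanged stands at 34.3% instead of 14.3%.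

(The readings are simulated with constants of no real substance; noise was put on by code.)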